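Work in millimolar per minute, because the question is how fast gas can be turned into target in each flask.

| setting | north-east | north-west | violet | green | grey |
|---|---|---|---|---|---|
| substrate | 0.80 M | 0.80 M | 0.80 M | 1.5 M | 3.0 M |
| gas phase | 200 mM (held) | 200 mM (held) | 200 mM (held) | 200 mM (held) | 200 mM (held) |
| catalyst | 8.4 mM | 2.8 mM | 5.6 mM | 5.6 mM | 5.6 mM |
| remark | run made earlier | run made earlier |  |  |  |
| time |  |  | 4.0 h | 4.0 h | 4.0 h |

| run | time / min | target / % |
|---|---|---|
| north-east | 6.00 | 0 |
| north-east | 15.0 | 3.1 |
| north-east | 20.0 | 3.9 |
| north-east | 30.0 | 8.6 |
| north-east | 40.0 | 10.9 |
| north-east | 50.0 | 14.9 |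
| north-west | 6.00 | 0 |
| north-west | 15.0 | 1.4 |
| north-west | 20.0 | 2.2 |
| north-west | 30.0 | 3.4 |
| north-west | 40.0 | 6.0 |
| north-west | 50.0 | 7.6 |

(scatter of a reading: 0.5 percentage points)

- the analysis behind the earlier runs scatters by 0.5 percentage points, standard deviation
- at the start none of the gas phase is in solution
- "hardly changes" means that all values lie within two and a half points (for a concentration: within two and a half percent of the largest)

- [target] at the end for violet, green, grey, in this order
- the course of these numbers from the first flask to the last (rises, then falls / falls all the way / hardly changes / rises all the way / falls, then rises)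

Write the balance of dissolved gas, the limiting reagent of the moment, with a saturation value of 200 mM against 0.80 M of substrate. Assume that it enters in proportion to its distance from saturation and leaves in proportion to [substrate][catalyst][dissolved gas]; at balance, the reciprocal rate is then the reciprocal of a ceiling plus a catalyst term falling with [catalyst].

Draw the curve from the readings. It starts flat, with target at 0% after 6.00 min in the north-east run, and then climbs. Between the second and last readings, the north-east slope is 2.70 mM min⁻¹ and the north-west slope 1.42 mM min⁻¹, each carrying the scatter of 0.5 percentage points. These two slopes give, as readings, a catalyst term of 1.41 min at 0.80 M and the gas ceiling, the rate at which gas enters liquid holding none, 4.92 mM min⁻¹; two runs give two constants, so this fit leaves nothing over to test it.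

Take the catalyst term as inversely proportional to [substrate], an assumption because neither run varied it. Holding each slope at the [substrate] charged, I reckon that violet climbs at 2.20 mM min⁻¹, green at 2.96 mM min⁻¹ and grey at 3.70 mM min⁻¹, still below the ceiling. The violet charge lasts 6.06 h at that slope, so I draw no knee in violet before the asked time. After the flat start, I reckon 0.515 M, 0.694 M and 0.866 M of target made, a rising row that stands as [target] as long as nothing consumes target.

The forecast, which differs from my row, gave 0.49 M, 0.49 M and 0.49 M, course hardly changes, on the ground that, if the rate is limited by gas or a saturated catalyst, “substrate hardly matters”.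

The flasks give 0.448 M, 0.519 M and 0.433 M: rises, then falls.

    gas phase ⇌ dissolved gas, rate k1*(csat - [dissolved gas]) (kL = 1.29 h⁻¹)
    substrate + dissolved gas + catalyst → catalyst + target (k = 681 M⁻² h⁻¹)
    substrate + target → side product (k = 0.193 M⁻¹ h⁻¹)

Counting each side product as two substrates, violet made 0.521 M of target by 4.00 h against the reckoned 0.515 M, and 0.0733 M of that had gone on to side product, though at 1.72 h target was still being made 6.53 times faster than it was used up. By 4.00 h grey had made 0.872 M against the reckoned 0.866 M and the 1.15 M that the ceiling read from the runs gives over that time, with dissolved gas at 0.0327 M, yet side product stood at 29.3% of the charge beside target at 14.4%, leaving [target] at 0.433 M.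

The data were computed with made-up constants; scatter was added.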